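The lignan numbering is used: C1 (bears OAc), C2 (guaiacyl), O3, C4 and C5 make up ring A, and C1, C5, C6 (veratryl), O7 and C8 make up ring B.
The five-membered ether ring A can be read as a carbonyl ylide (C2, O3, C4) laid across an alkene (C1=C5). Because C1 already carries an ester oxygen and C8 can be a lactone carbonyl, that alkene is the enol acetate of an α-keto-γ-lactone, a 3-acetoxybutenolide that is ring B.
The retrosynthesis first removes the phenol O–benzyl and C1 O–acetyl bonds, then cuts O7–C8 (ether closure, back to the C8 lactone), then C1–C2 and C4–C5 together in a [3+2] cut, and last takes the C6 carbinol back to an aryl ketone.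
In the forward direction ring B is built first as a γ-lactone and oxidised to the acetoxybutenolide, ring A is closed onto it by the cycloaddition, and ring B is then opened by hydride and closed again as the cyclic ether.
C6 comes from a Ru-catalysed asymmetric transfer hydrogenation. It sends the ylide to the opposite face, which sets C5 and C1, and exo approach of the E-ylide sets C2.
Key step: step 4

Remark: the keto acid, the O-benzylvanillin and the silylmethanol are taken as catalogue compounds, and the α-hydroxy lactone is carried as its C3 epimers because that centre becomes trigonal in the following step.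

Step 1
Reactants: 1 4-(3,4-dimethoxyphenyl)-4-oxobutanoic acid
Product: 3 (S)-5-(3,4-dimethoxyphenyl)dihydrofuran-2(3H)-one, via (S)-hydroxy acid 2 (not isolated)
Conditions: RuCl[(S,S)-TsDPEN](p-cymene) (1 mol %), HCO2H/Et3N (5:2), 40 °C
Reagents that add atoms: none
Why: Noyori–Ikariya asymmetric transfer hydrogenation of an aryl alkyl ketone, in which the CH/π contact between the p-cymene ligand and the veratryl ring in the six-membered hydride-transfer state exposes one ketone face, so the (S,S)-ligand should set C6 as S as it does for simple aryl alkyl ketones, and the γ-hydroxy acid lactonises in the acidic medium.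

Step 2
Reactants: 3 (S)-5-(3,4-dimethoxyphenyl)dihydrofuran-2(3H)-one
Product: 5 (5S)-5-(3,4-dimethoxyphenyl)-3-hydroxydihydrofuran-2(3H)-one (both C3 epimers), via potassium enolate 4 (not isolated)
Conditions: KN(SiMe3)2, THF, −78 °C; then 2-(phenylsulfonyl)-3-phenyloxaziridine, −78 °C; AcOH quench
Reagents that add atoms: 2-(phenylsulfonyl)-3-phenyloxaziridine, O=S(=O)(N1OC1c1ccccc1)c1ccccc1
Why: Davis oxidation of a lactone enolate is a standard α-hydroxylation; the new C3 centre (the trans (3R,5S) epimer should prevail) needs no control because step 3 erases it, and the C6 hydrogen is not acidic at this stage.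

Step 3
Reactants: 5 (5S)-5-(3,4-dimethoxyphenyl)-3-hydroxydihydrofuran-2(3H)-one
Product: 7 (S)-5-(3,4-dimethoxyphenyl)-2-oxo-2,5-dihydrofuran-3-yl acetate, via enol lactone 6 (not isolated)
Conditions: Dess–Martin periodinane (1.1 equiv), CH2Cl2, 0 °C → rt; then pyridine, Ac2O, 0 °C
Reagents that add atoms: acetic anhydride, CC(=O)OC(C)=O
Why: Dess–Martin oxidation of the secondary α-hydroxy lactone gives the 2,3-dione, which rests as its conjugated enol 6, and O-acetylation of this acidic enol with pyridine, a base too weak to remove the C6 hydrogen, traps it before it can self-condense; no stereocentre is formed.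

Step 4
Reactants: 7 (S)-5-(3,4-dimethoxyphenyl)-2-oxo-2,5-dihydrofuran-3-yl acetate; 8 4-(benzyloxy)-3-methoxybenzaldehyde; 9 (trimethylsilyl)methanol
Product: 12 (1R,2R,5R,6S)-2-[4-(benzyloxy)-3-methoxyphenyl]-6-(3,4-dimethoxyphenyl)-8-oxo-3,7-dioxabicyclo[3.3.0]octan-1-yl acetate, via α-chloro ether 10 (not isolated), via carbonyl ylide 11 (not isolated)
Conditions: 8 + 9 (2 equiv each), dry HCl, MgSO4, CH2Cl2, 0 °C; filter, evaporate; then 7, MeCN, CsF added last in portions, 0 °C → rt
Reagents that add atoms: none
Why: Proposed new method: dry HCl condenses 8 and 9 to α-chloro ether 10, and fluoride attack at silicon with departure of chloride (a 1,3-elimination that may run through the aryl-stabilised oxocarbenium ion) releases ylide 11, a four-electron dipole spread over C2, O3 and C4 whose carbanion character lies mainly on the unsubstituted C4. The closest known reaction type is this same fluoride-triggered release of non-stabilised carbonyl ylides and their [3+2] cycloaddition to acrylates, fumarates and maleates; new is the α-acyloxybutenolide as 2π partner, which should still react because the C8 carbonyl lowers the LUMO of C1=C5 and the acetyl group withdraws the donor lone pair of the C1 oxygen. Ring A closes by an intermolecular, suprafacial 4π+2π cycloaddition, concerted but asynchronous with C4–C5 running ahead of C1–C2, so the cis fusion of rings A and B follows from the cyclic alkene. C5 and C1 are set by attack on the butenolide face opposite the C6 veratryl group, and C2 by the E-ylide reacting in the exo mode (O3 turned away from ring B), which leaves the aryl group on the convex face, cis to the acetate. The step needs regio-, face and exo selectivity, secured in turn by the match of nucleophilic C4 with the β-carbon C5, by the C6 substituent, and by the aryl group avoiding the lactone ring. HCl and water are removed before 7 enters and CsF is added last to an excess of 10, so that fluoride is used up at silicon before it can attack the enol ester or the C6 hydrogen of 7.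

Step 5
Reactants: 12 (1R,2R,5R,6S)-2-[4-(benzyloxy)-3-methoxyphenyl]-6-(3,4-dimethoxyphenyl)-8-oxo-3,7-dioxabicyclo[3.3.0]octan-1-yl acetate
Product: 13 (2R,3S,4R)-2-[4-(benzyloxy)-3-methoxyphenyl]-4-[(S)-(3,4-dimethoxyphenyl)(hydroxy)methyl]-3-(hydroxymethyl)oxolan-3-ol
Conditions: LiAlH4, THF, 0 °C → rt; Fieser work-up (H2O, aq NaOH)
Reagents that add atoms: none
Why: Exhaustive LiAlH4 reduction of esters opens the ring B lactone to the C8 primary and C6 benzylic alcohols and cleaves the acetate in the same operation, without touching any of the four stereocentres or the benzyl ether.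

Step 6
Reactants: 13 (2R,3S,4R)-2-[4-(benzyloxy)-3-methoxyphenyl]-4-[(S)-(3,4-dimethoxyphenyl)(hydroxy)methyl]-3-(hydroxymethyl)oxolan-3-ol
Product: 15 (1S,2R,5R,6S)-2-[4-(benzyloxy)-3-methoxyphenyl]-6-(3,4-dimethoxyphenyl)-3,7-dioxabicyclo[3.3.0]octan-1-ol, via primary mesylate 14 (not isolated)
Conditions: MsCl (1.05 equiv), Et3N, CH2Cl2, −20 °C → rt
Reagents that add atoms: none
Why: Selective mesylation of the only primary hydroxyl followed by 5-exo-tet intramolecular Williamson-type displacement by the C6 hydroxyl is the usual closure of the 1,4-diols obtained from furofuranones; the C6–O bond is never broken, so C6 keeps its configuration, and the amine base is too weak to ionise the tertiary hydroxyl towards an oxirane.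

Step 7
Reactants: 15 (1S,2R,5R,6S)-2-[4-(benzyloxy)-3-methoxyphenyl]-6-(3,4-dimethoxyphenyl)-3,7-dioxabicyclo[3.3.0]octan-1-ol
Product: 16 (1S,2R,5R,6S)-2-[4-(benzyloxy)-3-methoxyphenyl]-6-(3,4-dimethoxyphenyl)-3,7-dioxabicyclo[3.3.0]octan-1-yl acetate
Conditions: Ac2O, Et3N, DMAP, CH2Cl2, rt → 40 °C
Reagents that add atoms: acetic anhydride, CC(=O)OC(C)=O
Why: Steglich-type DMAP-catalysed acylation is the standard way to esterify hindered tertiary alcohols, takes place at oxygen with retention at C1, and runs under basic conditions that the acid-labile benzylic ethers tolerate.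

Step 8
Reactants: 16 (1S,2R,5R,6S)-2-[4-(benzyloxy)-3-methoxyphenyl]-6-(3,4-dimethoxyphenyl)-3,7-dioxabicyclo[3.3.0]octan-1-yl acetate
Product: 17 (1S,2R,5R,6S)-6-(3,4-dimethoxyphenyl)-2-(4-hydroxy-3-methoxyphenyl)-3,7-dioxabicyclo[3.3.0]octan-1-yl acetate (CNP0107105.1)
Conditions: H2 (1 atm), 10% Pd/C, EtOAc, rt, stopped after one equivalent of H2
Reagents that add atoms: none
Why: Catalytic hydrogenolysis of an aryl benzyl ether in an aprotic solvent at one atmosphere is much faster than cleavage of the ring C2–O3 and C6–O7 benzylic bonds, so stopping at one equivalent of hydrogen should leave the bicycle, the acetate and all stereocentres intact.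

Compound list
1 | 4-(3,4-dimethoxyphenyl)-4-oxobutanoic acid | COc1ccc(C(=O)CCC(=O)O)cc1OC | starting material
2 | (S)-4-(3,4-dimethoxyphenyl)-4-hydroxybutanoic acid | COc1ccc([C@@H](O)CCC(=O)O)cc1OC | intermediate
3 | (S)-5-(3,4-dimethoxyphenyl)dihydrofuran-2(3H)-one | O=C1CC[C@@H](c2ccc(OC)c(OC)c2)O1 | intermediate
4 | potassium (S)-5-(3,4-dimethoxyphenyl)-4,5-dihydrofuran-2-olate (enolate of 3) | [K+].[O-]C1=CC[C@@H](c2ccc(OC)c(OC)c2)O1 | intermediate
5 | (5S)-5-(3,4-dimethoxyphenyl)-3-hydroxydihydrofuran-2(3H)-one, both C3 epimers | O=C1C(O)C[C@@H](c2ccc(OC)c(OC)c2)O1 | intermediate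
6 | (S)-5-(3,4-dimethoxyphenyl)-3-hydroxyfuran-2(5H)-one | OC1=C[C@@H](c2ccc(OC)c(OC)c2)OC1=O | intermediate
7 | (S)-5-(3,4-dimethoxyphenyl)-2-oxo-2,5-dihydrofuran-3-yl acetate | CC(=O)OC1=C[C@@H](c2ccc(OC)c(OC)c2)OC1=O | intermediate
8 | 4-(benzyloxy)-3-methoxybenzaldehyde | COc1cc(C=O)ccc1OCc1ccccc1 | starting material
9 | (trimethylsilyl)methanol | C[Si](C)(C)CO | starting material
10 | [4-(benzyloxy)-3-methoxyphenyl](chloro)methyl (trimethylsilyl)methyl ether, racemic | COc1cc(C(Cl)OC[Si](C)(C)C)ccc1OCc1ccccc1 | intermediate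
11 | (E)-carbonyl ylide, [4-(benzyloxy)-3-methoxybenzylidene]oxoniomethanide | COc1cc(/C=[O+]/[CH2-])ccc1OCc1ccccc1 | intermediate
12 | (1R,2R,5R,6S)-2-[4-(benzyloxy)-3-methoxyphenyl]-6-(3,4-dimethoxyphenyl)-8-oxo-3,7-dioxabicyclo[3.3.0]octan-1-yl acetate | COc1cc([C@H]2OC[C@@H]3[C@@H](c4ccc(OC)c(OC)c4)OC(=O)[C@]23OC(C)=O)ccc1OCc1ccccc1 | intermediate
13 | (2R,3S,4R)-2-[4-(benzyloxy)-3-methoxyphenyl]-4-[(S)-(3,4-dimethoxyphenyl)(hydroxy)methyl]-3-(hydroxymethyl)oxolan-3-ol | COc1cc([C@H]2OC[C@H]([C@@H](c3ccc(OC)c(OC)c3)O)[C@]2(O)CO)ccc1OCc1ccccc1 | intermediate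
14 | {(2R,3S,4R)-2-[4-(benzyloxy)-3-methoxyphenyl]-4-[(S)-(3,4-dimethoxyphenyl)(hydroxy)methyl]-3-hydroxyoxolan-3-yl}methyl methanesulfonate | COc1cc([C@H]2OC[C@H]([C@@H](c3ccc(OC)c(OC)c3)O)[C@]2(O)COS(C)(=O)=O)ccc1OCc1ccccc1 | intermediate
15 | (1S,2R,5R,6S)-2-[4-(benzyloxy)-3-methoxyphenyl]-6-(3,4-dimethoxyphenyl)-3,7-dioxabicyclo[3.3.0]octan-1-ol | COc1cc([C@H]2OC[C@@H]3[C@@H](c4ccc(OC)c(OC)c4)OC[C@]23O)ccc1OCc1ccccc1 | intermediate
16 | (1S,2R,5R,6S)-2-[4-(benzyloxy)-3-methoxyphenyl]-6-(3,4-dimethoxyphenyl)-3,7-dioxabicyclo[3.3.0]octan-1-yl acetate | COc1cc([C@H]2OC[C@@H]3[C@@H](c4ccc(OC)c(OC)c4)OC[C@]23OC(C)=O)ccc1OCc1ccccc1 | intermediate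
17 | (1S,2R,5R,6S)-6-(3,4-dimethoxyphenyl)-2-(4-hydroxy-3-methoxyphenyl)-3,7-dioxabicyclo[3.3.0]octan-1-yl acetate | COc1cc([C@H]2OC[C@@H]3[C@@H](c4ccc(OC)c(OC)c4)OC[C@]23OC(C)=O)ccc1O | target

Total step count: 8. Longest linear sequence: 8 steps, from 1 to 17 (8 and 9 enter as bought).

Steps most likely to fail

Step 4.
- **Risk:** The short-lived ylide may be lost to self-reaction or to unconverted aldehyde faster than it adds to a trisubstituted, donor-bearing alkene. The electron-rich chloro ether may decompose before fluoride reaches it. Fluoride may cleave the enol ester or remove the C6 hydrogen of 7, which would erode enantiopurity. The exo/endo preference at C2 may also be weak.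
- **Fallback:** The C1 oxygen is brought in after the cycloaddition, so that the 2π partner is a plain enoate-type butenolide, the class for which this ylide chemistry is established. The detour sets out from lactone 3. LiN(iPr)2 and then PhSeBr should give (5S)-5-(3,4-dimethoxyphenyl)-3-(phenylselanyl)dihydrofuran-2(3H)-one F1. H2O2 oxidation and selenoxide syn-elimination lead to (S)-5-(3,4-dimethoxyphenyl)furan-2(5H)-one F2. Ylide 11, released from 10 with CsF as in step 4, adds anti to the veratryl group to give the C1-unsubstituted furofuranone F3. KN(SiMe3)2 and the oxaziridine of step 2 hydroxylate the ring-fusion enolate, where only the cis-fused outcome is possible, to give the α-hydroxy lactone F4. LiAlH4 reduces F4 to triol 13, where the route is rejoined.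

Step 6.
- **Risk:** Sulfonylation may fail to discriminate between the neopentyl-type primary hydroxyl and the benzylic one, and ionisation at C6 would then put its configuration at risk. Displacement at the hindered C8 may be slow, and closure of the tertiary hydroxyl to an oxirane may intervene.
- **Fallback:** Ring B is never opened. The detour sets out from cycloadduct 12. Excess iBu2AlH in CH2Cl2 at −78 °C removes the acetate and stops the lactone at the lactol diol F5. Ionic reduction of the derived oxocarbenium ion with Et3SiH and BF3·OEt2 at −78 °C gives alcohol 15 directly, in place of steps 5 and 6. The low temperature is what protects the C2–O3 and C6–O7 benzylic bonds.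

Step 3.
- **Risk:** The periodinane may oxidise the electron-rich enol further, and the free enol may self-condense. Contact with base may cost C6 integrity through γ-deprotonation or through reversible β-elimination of the carboxylate.
- **Fallback:** An enamine is cleaved oxidatively instead of an alcohol being oxidised. The detour sets out from lactone 3. tert-Butoxybis(dimethylamino)methane (Bredereck's reagent) in toluene at 90 °C should give the enaminolactone (S,E)-3-[(dimethylamino)methylidene]-5-(3,4-dimethoxyphenyl)dihydrofuran-2(3H)-one F6. Dye-sensitised photooxygenation (O2, tetraphenylporphyrin, hν, CH2Cl2, −78 °C) cleaves its C=C bond through a dioxetane to enol 6. Acetylation in the same flask with Ac2O and pyridine gives 7, where the route is rejoined, and the detour replaces steps 2 and 3.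

Further compounds
F1 | step 4 | (5S)-5-(3,4-dimethoxyphenyl)-3-(phenylselanyl)dihydrofuran-2(3H)-one, both C3 epimers | O=C1C([Se]c2ccccc2)C[C@@H](c2ccc(OC)c(OC)c2)O1
F2 | step 4 | (S)-5-(3,4-dimethoxyphenyl)furan-2(5H)-one | O=C1C=C[C@@H](c2ccc(OC)c(OC)c2)O1
F3 | step 4 | (1S,2S,5R,6S)-2-[4-(benzyloxy)-3-methoxyphenyl]-6-(3,4-dimethoxyphenyl)-3,7-dioxabicyclo[3.3.0]octan-8-one | COc1cc([C@H]2OC[C@@H]3[C@@H](c4ccc(OC)c(OC)c4)OC(=O)[C@H]23)ccc1OCc1ccccc1
F4 | step 4 | (1R,2R,5R,6S)-2-[4-(benzyloxy)-3-methoxyphenyl]-6-(3,4-dimethoxyphenyl)-1-hydroxy-3,7-dioxabicyclo[3.3.0]octan-8-one | COc1cc([C@H]2OC[C@@H]3[C@@H](c4ccc(OC)c(OC)c4)OC(=O)[C@]23O)ccc1OCc1ccccc1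
F5 | step 6 | (1R,2R,5R,6S)-2-[4-(benzyloxy)-3-methoxyphenyl]-6-(3,4-dimethoxyphenyl)-3,7-dioxabicyclo[3.3.0]octane-1,8-diol, lactol, both C8 anomers | COc1cc([C@H]2OC[C@@H]3[C@@H](c4ccc(OC)c(OC)c4)OC(O)[C@]23O)ccc1OCc1ccccc1
F6 | step 3 | (S,E)-3-[(dimethylamino)methylidene]-5-(3,4-dimethoxyphenyl)dihydrofuran-2(3H)-one | CN(C)/C=C1\C[C@@H](c2ccc(OC)c(OC)c2)OC1=O
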